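**Retrosynthetic overview**
1. Target 24 ← phenol debenzylation, 10α-OH-directed α-epoxidation of C3=C4 and C8 esterification of guai-3-ene-8β,10α-diol 19 ← reductive 1,3-transposition of guai-4-en-3-one 15 (sets 5β-H).
2. 15 ← photochemical skeletal rearrangement of 8β-hydroxyeudesma-1,4-dien-3-one 14. The enabling feature is the cross-conjugated dienone of ring A (C1=C2, C3=O, C4=C5 with the C4 methyl) whose quaternary C10 is shared with six-membered ring B.
3. In that step C1–C5 bonding and C5–C10 cleavage turn ring B (C5,C6,C7,C8,C9,C10) into the seven-membered ring (C1,C10,C9,C8,C7,C6,C5) and ring A into the cyclopentenone; water captures C10.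
4. 14 ← Robinson annulation (chiral-imine Michael addition, aldol) of ketone 5 with ethyl vinyl ketone, then C8 reduction and 1,2-dehydrogenation; 5 ← asymmetric conjugate addition of iPr2Zn to quinone monoketal 3 ← 4-methoxy-2-methylphenol 1.
5. Ring order: ring B carbocycle (from the arene), ring A (annulation), then 6/6 → 5/7 remodelling, epoxide last.

Key step: step 9

**Remarks**
- Bicyclic compounds carry eudesmane numbering (ring A: C1–C5, C10; ring B: C5–C10; C14 on C10, C15 on C4, isopropyl on C7) or guaiane numbering (five-ring C1–C5; seven-ring C1, C10, C9, C8, C7, C6, C5; C14 on C10, C15 on C4).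
- Assumption: the copper phosphoramidite catalyst is taken to attack dienone 3 with the same facial sense it shows with cyclohex-2-enone. The ligand antipode in step 3 follows from this; the other antipode would be used if the sense were opposite.

**Route**

Step 1
Reactants: 1 4-methoxy-2-methylphenol
Product: 2 4,4-dimethoxy-2-methylcyclohexa-2,5-dien-1-one
Conditions: PhI(OAc)2, MeOH, 0 °C to 20 °C
Reagents that add atoms: methanol, CO
Why: Oxidative dearomatisation of a para-methoxyphenol, in which methanol traps the phenoxenium ion at C4 to give the quinone monoketal; no stereocentre is formed.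

Step 2
Reactants: 2 4,4-dimethoxy-2-methylcyclohexa-2,5-dien-1-one
Product: 3 7-methyl-1,4-dioxaspiro[4.5]deca-6,9-dien-8-one
Conditions: HOCH2CH2OH, BF3·OEt2 (cat.), DME, 20 °C
Reagents that add atoms: ethane-1,2-diol, OCCO
Why: Lewis-acid-catalysed transketalisation replaces the labile dimethyl ketal by the dioxolane, which should survive the aqueous acetic acid of step 5; no stereocentre is formed.

Step 3
Reactants: 3 7-methyl-1,4-dioxaspiro[4.5]deca-6,9-dien-8-one
Product: 4 (10R)-7-methyl-10-(propan-2-yl)-1,4-dioxaspiro[4.5]dec-6-en-8-one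
Conditions: iPr2Zn, Cu(OTf)2 (2 mol%), O,O'-[(R)-1,1'-binaphthyl-2,2'-diyl] N,N-bis[(S)-1-phenylethyl]phosphoramidite (4 mol%), toluene, −30 °C; aq. NH4Cl
Reagents that add atoms: diisopropylzinc, CC(C)[Zn]C(C)C
Why: Copper-catalysed asymmetric conjugate addition of a dialkylzinc to a benzoquinone monoketal, in which the α-methyl group deactivates the C6=C7 enone so that isopropyl should add only at C10, and the chiral ligand selects the enantiotopic face to set the future C7 as (R).

Step 4
Reactants: 4 (10R)-7-methyl-10-(propan-2-yl)-1,4-dioxaspiro[4.5]dec-6-en-8-one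
Product: 5 (6R)-9-methyl-6-(propan-2-yl)-1,4-dioxaspiro[4.5]decan-8-one (both C9 epimers)
Conditions: H2 (1 atm), Pd/C, EtOAc, 20 °C
Reagents that add atoms: none
Why: Heterogeneous hydrogenation of the remaining enone double bond; the methyl-bearing centre forms as a mixture, which does not matter because it becomes the enamine carbon in step 5.

Step 5
Reactants: 5 (6R)-9-methyl-6-(propan-2-yl)-1,4-dioxaspiro[4.5]decan-8-one; 6 (R)-1-phenylethylamine; 7 pent-1-en-3-one
Product: 10 (6R,9R)-9-methyl-9-(3-oxopentyl)-6-(propan-2-yl)-1,4-dioxaspiro[4.5]decan-8-one, via imine 8 (not isolated), via Michael adduct imine 9 (not isolated)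
Conditions: 6, toluene, reflux (−H2O); then 7, THF, 40 °C; then 20% aq. AcOH, 20 °C
Reagents that add atoms: water, O
Why: Asymmetric Michael addition by the chiral-imine method, in which the more substituted secondary enamine tautomer of 8 adds to the enone through a chair-like aza-ene transition state on the face anti to the phenyl group of the (R)-auxiliary, creating the quaternary centre (future C10) with methyl cis to isopropyl; this is the same auxiliary and ring-stereocentre pairing that converts (+)-dihydrocarvone into (+)-α-cyperone.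

Step 6
Reactants: 10 (6R,9R)-9-methyl-9-(3-oxopentyl)-6-(propan-2-yl)-1,4-dioxaspiro[4.5]decan-8-one
Product: 12 (7R,10R)-eudesm-4-ene-3,8-dione, via enone ketal 11 (not isolated)
Conditions: NaOMe (cat.), MeOH, 60 °C; then 3 M aq. HCl, THF, 40 °C
Reagents that add atoms: water, O
Why: Intramolecular aldol condensation (second stage of the Robinson annulation) closes ring A as the 4-methyl enone while the ketal still masks C8, and aqueous acid then frees the C8 ketone; C7 becomes enolisable but its equatorial 7β-isopropyl group is the thermodynamic epimer.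

Step 7
Reactants: 12 (7R,10R)-eudesm-4-ene-3,8-dione
Product: 13 (7R,8R,10R)-8-hydroxyeudesm-4-en-3-one (8β-OH)
Conditions: LiBH(s-Bu)3, THF, −78 °C; aq. NH4Cl
Reagents that add atoms: none
Why: Chemoselective and stereoselective ketone reduction by a bulky trialkylborohydride, in which the saturated C8 ketone should react far faster than the hindered tetrasubstituted enone and hydride enters from the α face, away from the syn-axial C10 methyl, to give the axial 8β-alcohol cis to the isopropyl group (as in menthone to neomenthol).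

Step 8
Reactants: 13 (7R,8R,10R)-8-hydroxyeudesm-4-en-3-one
Product: 14 (7R,8R,10S)-8-hydroxyeudesma-1,4-dien-3-one
Conditions: DDQ, 1,4-dioxane, reflux
Reagents that add atoms: none
Why: Quinone dehydrogenation of a 4-en-3-one to the cross-conjugated 1,4-dien-3-one under neutral conditions (hydride abstraction from C1 of the 2,4-dienol), as in steroid 1,2-dehydrogenation; the free secondary alcohol is tolerated and no stereocentre changes.

Step 9
Reactants: 14 (7R,8R,10S)-8-hydroxyeudesma-1,4-dien-3-one
Product: 15 (1R,7R,8R,10R)-8,10-dihydroxyguai-4-en-3-one (1α-H, 8β-OH, 10α-OH, 10β-methyl)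
Conditions: hν (medium-pressure Hg lamp, Pyrex, λ > 300 nm), AcOH/H2O 1:1, N2, 20 °C
Reagents that add atoms: water, O
Why: Excitation of the cross-conjugated dienone and C1–C5 bonding give a transient cyclopropyl oxyallyl zwitterion that acetic acid protonates on oxygen, after which the C5–C10 cyclopropane bond breaks and water adds to C10; the closest known reaction is the santonin-type photorearrangement of 4-methylcyclohexa-2,5-dienones to 5/7-fused hydroxy ketones in aqueous acid. The cyclopentenone ring (C1–C5) is closed by this transannular C1–C5 bonding (a 3-exo closure onto the dienone whose new bond is kept), whereas the seven-membered ring is not closed but arises by one-atom expansion of ring B, C10 giving up its bond to C5 so that the ring path runs through C1. C1 is controlled by the quaternary C10 centre, because C10 can only swing to the face of its own β-methyl if ring B is to stay cis-fused on the cyclopropane, which leaves H-1 on the α face. C10 is set by inversion, water entering opposite to the departing C5, which gives the 10α-hydroxy-10β-methyl centre. The selectivity needed is the 5/7-fused hydroxy ketone over the lumiketone and over the spiro isomer: aqueous acid intercepts the zwitterion before its sigmatropic shift, and the C4 methyl group stabilises positive charge at C4 so that C5–C10 and not C1–C10 is cleaved. C7 and C8 are untouched and the axial 8β-hydroxyl cannot reach C10.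

Step 10
Reactants: 15 (1R,7R,8R,10R)-8,10-dihydroxyguai-4-en-3-one
Product: 16 4-methylbenzenesulfonylhydrazone of 15 (C=N geometry not defined)
Conditions: TsNHNH2, EtOH, 50 °C
Reagents that add atoms: 4-methylbenzenesulfonohydrazide, Cc1ccc(cc1)S(=O)(=O)NN
Why: Condensation of the enone carbonyl with a sulfonylhydrazide gives the α,β-unsaturated tosylhydrazone; no stereocentre is affected.

Step 11
Reactants: 16 4-methylbenzenesulfonylhydrazone of 15
Product: 19 (1R,5S,7R,8R,10R)-guai-3-ene-8,10-diol (1α-H, 5β-H), via tosylhydrazine 17 (not isolated), via allylic diazene 18 (not isolated)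
Conditions: catecholborane (excess), CHCl3, 0 °C to 20 °C; then NaOAc·3H2O, reflux
Reagents that add atoms: none
Why: Reductive 1,3-transposition of an enone tosylhydrazone with catecholborane, in which hydride should add to C3 from the α face (opposite C10 and its β-methyl, which sit over the β face), loss of sulfinate gives the 3β-diazene, and its suprafacial 1,5-hydrogen shift with loss of N2 places hydrogen on the β face of C5 and moves the double bond to C3=C4, as steroidal 4-en-3-ones give 5β-3-enes.

Step 12
Reactants: 19 (1R,5S,7R,8R,10R)-guai-3-ene-8,10-diol; 20 4-(benzyloxy)-3-methoxybenzoic acid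
Product: 22 (1R,5S,7R,8R,10R)-10-hydroxyguai-3-en-8-yl 4-(benzyloxy)-3-methoxybenzoate, via mixed anhydride 21 (not isolated)
Conditions: 20, 2,4,6-trichlorobenzoyl chloride, Et3N, THF, 20 °C; then 19, DMAP, toluene, 60 °C
Reagents that add atoms: none
Why: Yamaguchi esterification through the mixed anhydride acylates only the secondary C8 hydroxyl, the tertiary C10 hydroxyl being inert, with retention at C8.

Step 13
Reactants: 22 (1R,5S,7R,8R,10R)-10-hydroxyguai-3-en-8-yl 4-(benzyloxy)-3-methoxybenzoate
Product: 23 (1R,3R,4S,5S,7R,8R,10R)-3,4-epoxy-10-hydroxyguaian-8-yl 4-(benzyloxy)-3-methoxybenzoate (3α,4α-epoxide)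
Conditions: VO(acac)2 (cat.), t-BuOOH, CH2Cl2, 0 °C to 20 °C
Reagents that add atoms: tert-butyl hydroperoxide, CC(C)(C)OO
Why: Hydroxyl-directed vanadium-catalysed epoxidation of a bishomoallylic tertiary alcohol, in which the 10α-hydroxyl should hold the vanadium peroxide under the α face of the cyclopentene while the 10β-methyl shields the β face, setting C3 and C4 together as the α-epoxide; the syn hydroxyl cannot open the epoxide from the rear.

Step 14
Reactants: 23 (1R,3R,4S,5S,7R,8R,10R)-3,4-epoxy-10-hydroxyguaian-8-yl 4-(benzyloxy)-3-methoxybenzoate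
Product: 24 (1R,3R,4S,5S,7R,8R,10R)-3,4-epoxy-10-hydroxyguaian-8-yl 4-hydroxy-3-methoxybenzoate (target)
Conditions: H2 (1 atm), Pd/C, EtOAc, 20 °C
Reagents that add atoms: none
Why: Hydrogenolysis of the aryl benzyl ether over palladium on carbon under neutral conditions frees the phenol, while the aliphatic trisubstituted epoxide, the ester and the tertiary alcohol are neither benzylic nor allylic and should persist.

**Compound list**
1 | 4-methoxy-2-methylphenol | COc1ccc(O)c(C)c1 | starting material
2 | 4,4-dimethoxy-2-methylcyclohexa-2,5-dien-1-one | COC1(OC)C=CC(=O)C(C)=C1 | intermediate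
3 | 7-methyl-1,4-dioxaspiro[4.5]deca-6,9-dien-8-one | CC1=CC2(OCCO2)C=CC1=O | intermediate
4 | (10R)-7-methyl-10-(propan-2-yl)-1,4-dioxaspiro[4.5]dec-6-en-8-one | CC1=CC2(OCCO2)[C@@H](C(C)C)CC1=O | intermediate
5 | (6R)-9-methyl-6-(propan-2-yl)-1,4-dioxaspiro[4.5]decan-8-one, both C9 epimers | CC1CC2(OCCO2)[C@@H](C(C)C)CC1=O | intermediate
6 | (R)-1-phenylethylamine | C[C@@H](N)c1ccccc1 | starting material
7 | pent-1-en-3-one (ethyl vinyl ketone) | CCC(=O)C=C | starting material
8 | N-[(1R)-1-phenylethyl]imine of 5 | CC1CC2(OCCO2)[C@@H](C(C)C)CC1=N[C@H](C)c1ccccc1 | intermediate (not isolated)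
9 | N-[(1R)-1-phenylethyl]imine of 10 (Michael adduct) | CCC(=O)CC[C@]1(C)CC2(OCCO2)[C@@H](C(C)C)CC1=N[C@H](C)c1ccccc1 | intermediate (not isolated)
10 | (6R,9R)-9-methyl-9-(3-oxopentyl)-6-(propan-2-yl)-1,4-dioxaspiro[4.5]decan-8-one | CCC(=O)CC[C@]1(C)CC2(OCCO2)[C@@H](C(C)C)CC1=O | intermediate
11 | (7R,10R)-eudesm-4-ene-3,8-dione 8-(ethane-1,2-diyl ketal) | O=C1CC[C@]2(C)CC3(OCCO3)[C@@H](C(C)C)CC2=C1C | intermediate (not isolated)
12 | (7R,10R)-eudesm-4-ene-3,8-dione (7β-isopropyl, 10β-methyl) | O=C1CC[C@]2(C)CC(=O)[C@@H](C(C)C)CC2=C1C | intermediate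
13 | (7R,8R,10R)-8-hydroxyeudesm-4-en-3-one (8β-OH) | O=C1CC[C@]2(C)C[C@@H](O)[C@@H](C(C)C)CC2=C1C | intermediate
14 | (7R,8R,10S)-8-hydroxyeudesma-1,4-dien-3-one | O=C1C=C[C@]2(C)C[C@@H](O)[C@@H](C(C)C)CC2=C1C | intermediate
15 | (1R,7R,8R,10R)-8,10-dihydroxyguai-4-en-3-one (1α-H, 8β-OH, 10α-OH) | O[C@@H]1C[C@@](C)(O)[C@@H]2CC(=O)C(C)=C2C[C@@H]1C(C)C | intermediate
16 | 4-methylbenzenesulfonylhydrazone of 15 | O[C@@H]1C[C@@](C)(O)[C@@H]2CC(=NNS(=O)(=O)c3ccc(C)cc3)C(C)=C2C[C@@H]1C(C)C | intermediate
17 | N'-[(1R,3S,7R,8R,10R)-8,10-dihydroxyguai-4-en-3-yl]-4-methylbenzenesulfonohydrazide (N- and O-borylated in the flask) | O[C@@H]1C[C@@](C)(O)[C@@H]2C[C@H](NNS(=O)(=O)c3ccc(C)cc3)C(C)=C2C[C@@H]1C(C)C | intermediate (not isolated)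
18 | (1R,3S,7R,8R,10R)-3-diazenylguai-4-ene-8,10-diol (3β-diazene) | O[C@@H]1C[C@@](C)(O)[C@@H]2C[C@H](N=N)C(C)=C2C[C@@H]1C(C)C | intermediate (not isolated)
19 | (1R,5S,7R,8R,10R)-guai-3-ene-8,10-diol (1α-H, 5β-H) | O[C@@H]1C[C@@](C)(O)[C@@H]2CC=C(C)[C@H]2C[C@@H]1C(C)C | intermediate
20 | 4-(benzyloxy)-3-methoxybenzoic acid | COc1cc(C(=O)O)ccc1OCc1ccccc1 | starting material
21 | 4-(benzyloxy)-3-methoxybenzoic 2,4,6-trichlorobenzoic anhydride | COc1cc(C(=O)OC(=O)c2c(Cl)cc(Cl)cc2Cl)ccc1OCc1ccccc1 | intermediate (not isolated)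
22 | (1R,5S,7R,8R,10R)-10-hydroxyguai-3-en-8-yl 4-(benzyloxy)-3-methoxybenzoate | COc1cc(C(=O)O[C@@H]2C[C@@](C)(O)[C@@H]3CC=C(C)[C@H]3C[C@@H]2C(C)C)ccc1OCc1ccccc1 | intermediate
23 | (1R,3R,4S,5S,7R,8R,10R)-3,4-epoxy-10-hydroxyguaian-8-yl 4-(benzyloxy)-3-methoxybenzoate | COc1cc(C(=O)O[C@@H]2C[C@@](C)(O)[C@@H]3C[C@H]4O[C@@]4(C)[C@H]3C[C@@H]2C(C)C)ccc1OCc1ccccc1 | intermediate
24 | (1R,3R,4S,5S,7R,8R,10R)-3,4-epoxy-10-hydroxyguaian-8-yl 4-hydroxy-3-methoxybenzoate | COc1cc(C(=O)O[C@@H]2C[C@@](C)(O)[C@@H]3C[C@H]4O[C@@]4(C)[C@H]3C[C@@H]2C(C)C)ccc1O | target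

**Totals**
Total step count: 14. Longest linear sequence: 14 steps (1 to 24); acid 20, amine 6 and enone 7 are purchased.

**Steps most likely to fail**

Step 9. The hydroxy enone may be photolysed further as it accumulates in the aqueous medium, and the C10 cation may lose a proton in competition with hydration. The fallback sets out from 14 and runs the rearrangement as an acetolysis. Irradiation in anhydrous acetic acid lets acetate collapse on C10 and should give the tertiary acetate (1R,7R,8R,10R)-10-acetoxy-8-hydroxyguai-4-en-3-one F1, the ester form in which this class of photoproduct is most robust. F1 is condensed with tosylhydrazide to the tosylhydrazone F2 and reduced with catecholborane to the tosylhydrazine F3. On heating with NaOAc·3H2O, F3 passes through the diazene F4 to the transposed alkene acetate F5. LiAlH4 in THF at 0 °C then cleaves the tertiary acetate, and the sequence comes back to the route at 19.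

Step 11. Hydride may be delivered to C3 from the β face instead of the α face, which would end in the cis-fused 5α-H alkene.

Step 13. Epoxidation may occur from the β face if steric approach control overrides delivery from the 10α-hydroxyl. The fallback sets out from 22 and builds the epoxide in two stages that invert the facial outcome. NBS in aqueous acetone at 0 °C should form the bromonium ion on the more accessible β face, and water opens it at the tertiary C4 from the α face to give the bromohydrin F6 (3β-bromo-4α-hydroxy). K2CO3 in MeOH at 0 °C then closes the ring with inversion at C3 to the 3α,4α-epoxide, and the fallback comes back at 23.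

**Further compounds**
F1 | step 9 | (1R,7R,8R,10R)-10-acetoxy-8-hydroxyguai-4-en-3-one | O[C@@H]1C[C@@](C)(OC(C)=O)[C@@H]2CC(=O)C(C)=C2C[C@@H]1C(C)C
F2 | step 9 | 4-methylbenzenesulfonylhydrazone of F1 | O[C@@H]1C[C@@](C)(OC(C)=O)[C@@H]2CC(=NNS(=O)(=O)c3ccc(C)cc3)C(C)=C2C[C@@H]1C(C)C
F3 | step 9 | N'-[(1R,3S,7R,8R,10R)-10-acetoxy-8-hydroxyguai-4-en-3-yl]-4-methylbenzenesulfonohydrazide | O[C@@H]1C[C@@](C)(OC(C)=O)[C@@H]2C[C@H](NNS(=O)(=O)c3ccc(C)cc3)C(C)=C2C[C@@H]1C(C)C
F4 | step 9 | (1R,3S,7R,8R,10R)-10-acetoxy-3-diazenylguai-4-en-8-ol | O[C@@H]1C[C@@](C)(OC(C)=O)[C@@H]2C[C@H](N=N)C(C)=C2C[C@@H]1C(C)C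
F5 | step 9 | (1R,5S,7R,8R,10R)-10-acetoxyguai-3-en-8-ol | O[C@@H]1C[C@@](C)(OC(C)=O)[C@@H]2CC=C(C)[C@H]2C[C@@H]1C(C)C
F6 | step 13 | (1R,3S,4S,5S,7R,8R,10R)-3-bromo-4,10-dihydroxyguaian-8-yl 4-(benzyloxy)-3-methoxybenzoate (3β-Br, 4α-OH) | COc1cc(C(=O)O[C@@H]2C[C@@](C)(O)[C@@H]3C[C@H](Br)[C@@](C)(O)[C@H]3C[C@@H]2C(C)C)ccc1OCc1ccccc1
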